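The route is built on a single disconnection: the C3–C3a bond of the trans-2-aryl-3-(hydroxymethyl)-2,3-dihydrobenzofuran, whose exocyclic CH2OH carbon is read as the former C4 carbonyl of an (S)-flavanone. Treating flavanone 9 with trivalent iodine in acidic trimethyl orthoformate moves the ring A carbon C4a from C4 to C3 in one operation. The pyranone contracts to the dihydrofuran, C4 leaves the ring as a methyl ester, and C3 is set trans to the C2 aryl group fixed earlier by asymmetric rhodium catalysis. The precursor is a 6-bromo-8-methoxyflavanone carrying a 3-methoxy-4-pivaloyloxyphenyl group at C2. Its product later becomes the benzylic bromide that alkylates an arm-bearing (R)-β-benzyl lactone.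

Key step: step 6

Assumption: the (S) antipode of MeO-F12-BIPHEP is taken to give the 2S flavanone in step 5 and (S,S)-Et-DuPhos the R succinate in step 22; if a first run shows the opposite sense, the other ligand antipode is used.

**Dihydrobenzofuran fragment (steps 1–11)**

Step 1
Reactants: 1 2'-hydroxy-3'-methoxyacetophenone
Product: 2 5'-bromo-2'-hydroxy-3'-methoxyacetophenone
Conditions: NBS (1.05 equiv), MeCN, 0 °C → rt
Reagents that add atoms: N-bromosuccinimide, O=C1CCC(=O)N1Br
Why: Electrophilic aromatic bromination goes para to the free phenol, the only strongly activated position that is not blocked.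

Step 2
Reactants: 2 5'-bromo-2'-hydroxy-3'-methoxyacetophenone; 3 N,N-dimethylformamide dimethyl acetal
Product: 5 6-bromo-8-methoxy-4H-chromen-4-one, via enaminone 4 (not isolated)
Conditions: 3 (2 equiv), toluene, 100 °C; then conc. HCl, CH2Cl2, 40 °C
Reagents that add atoms: none
Why: Condensation of the methyl ketone with the amide acetal gives the enaminone, and acid then drives conjugate addition of the phenol with loss of dimethylamine (enaminone route to chromones).

Step 3
Reactants: 6 4-bromo-2-methoxyphenol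
Product: 7 4-bromo-2-methoxyphenyl pivalate
Conditions: PivCl, Et3N, DMAP (cat.), CH2Cl2, 0 °C → rt
Reagents that add atoms: pivaloyl chloride, CC(C)(C)C(=O)Cl
Why: DMAP-catalysed O-acylation installs a hindered, electron-withdrawing ester that makes the future 2-aryl ring electron-poor for step 6.

Step 4
Reactants: 7 4-bromo-2-methoxyphenyl pivalate
Product: 8 [3-methoxy-4-(pivaloyloxy)phenyl]boronic acid
Conditions: B2(OH)4 (1.5 equiv), KOAc (3 equiv), [PdCl(XPhos)(2'-aminobiphenyl-2-yl)] (1 mol%), XPhos (2 mol%), EtOH, 80 °C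
Reagents that add atoms: tetrahydroxydiboron, OB(O)B(O)O
Why: Miyaura-type borylation with tetrahydroxydiboron gives the boronic acid directly, and the weak acetate base leaves the hindered aryl ester intact.

Step 5
Reactants: 5 6-bromo-8-methoxy-4H-chromen-4-one; 8 [3-methoxy-4-(pivaloyloxy)phenyl]boronic acid
Product: 9 (2S)-6-bromo-8-methoxy-2-[3-methoxy-4-(pivaloyloxy)phenyl]chroman-4-one
Conditions: 8 (3 equiv), [Rh(OH)(cod)]2 (1.5 mol%), (S)-MeO-F12-BIPHEP (3.3 mol%), CH2Cl2/H2O 10:1, 20 °C
Reagents that add atoms: none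
Why: In this Hayashi–Miyaura asymmetric 1,4-addition the aryl–rhodium species (monovalent rhodium, inert to the aryl bromide) adds to C2 of the chromone on the face chosen by the electron-poor atropisomeric bisphosphine, which sets C2 as S, while the mild two-phase conditions should suppress ring opening of the flavanone and a second addition.

Step 6
Reactants: 9 (2S)-6-bromo-8-methoxy-2-[3-methoxy-4-(pivaloyloxy)phenyl]chroman-4-one
Product: 12 methyl (2S,3S)-5-bromo-7-methoxy-2-[3-methoxy-4-(pivaloyloxy)phenyl]-2,3-dihydrobenzofuran-3-carboxylate, via enol ether 10 (not isolated), via iodane 11 (not isolated)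
Conditions: PhI(OAc)2 (1.2 equiv), conc. H2SO4 (2 equiv), HC(OMe)3, 0 °C → rt
Reagents that add atoms: trimethyl orthoformate, COC(OC)OC
Why: Acid and orthoformate turn the C4 ketone into methyl enol ether 10, whose C3 is attacked by electrophilic trivalent iodine on the face anti to the pseudo-equatorial 2-aryl group, giving ketal 11 with an equatorial C3–I bond. That bond is anti-periplanar to the C4–C4a ring bond, so the ring A carbon C4a shifts from C4 to C3 with inversion as iodobenzene (monovalent iodine) departs, and the dimethoxycarbenium ion left at the expelled C4 collapses to the methyl ester. The closest known reaction type is the oxidative ring contraction of flavanones to methyl trans-2-aryl-2,3-dihydrobenzofuran-3-carboxylates by trivalent thallium or trivalent iodine in trimethyl orthoformate. The five-membered ring is closed by contraction of the six-membered ring through a 1,2-aryl shift that forms the C3–C3a bond, not by an exo or endo cyclisation of a chain. The new C3 centre is controlled by the C2 centre, because anti addition of iodine followed by invertive migration places the ester trans to the aryl group and gives 2S,3S. The step needs ring A to migrate in preference to the 2-aryl group and C2 not to ionise or ring-open; the pivalate lowers the migratory aptitude and cation-stabilising power of the 2-aryl ring, the ring oxygen ortho to C4a keeps ring A a good migrating group, and the bromine blocks the position para to that oxygen against electrophilic attack.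

Step 7
Reactants: 12 methyl (2S,3S)-5-bromo-7-methoxy-2-[3-methoxy-4-(pivaloyloxy)phenyl]-2,3-dihydrobenzofuran-3-carboxylate
Product: 13 4-[(2S,3R)-5-bromo-3-(hydroxymethyl)-7-methoxy-2,3-dihydrobenzofuran-2-yl]-2-methoxyphenol
Conditions: LiAlH4 (3 equiv), THF, 0 °C; Rochelle salt work-up
Reagents that add atoms: none
Why: Hydride reduction converts the methyl ester into the primary alcohol and cleaves the aryl pivalate in the same operation, while the aryl bromide is inert at 0 °C and the trans C3 centre is not at risk (the descriptor changes to R only through priority).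

Step 8
Reactants: 13 4-[(2S,3R)-5-bromo-3-(hydroxymethyl)-7-methoxy-2,3-dihydrobenzofuran-2-yl]-2-methoxyphenol
Product: 14 [(2S,3R)-2-(4-benzyloxy-3-methoxyphenyl)-5-bromo-7-methoxy-2,3-dihydrobenzofuran-3-yl]methanol
Conditions: BnBr (1.1 equiv), K2CO3, acetone, 56 °C
Reagents that add atoms: benzyl bromide, BrCc1ccccc1
Why: Williamson etherification under carbonate conditions alkylates only the phenoxide and leaves the primary alcohol untouched.

Step 9
Reactants: 14 [(2S,3R)-2-(4-benzyloxy-3-methoxyphenyl)-5-bromo-7-methoxy-2,3-dihydrobenzofuran-3-yl]methanol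
Product: 15 tert-butyldimethylsilyl ether of 14
Conditions: TBSCl, imidazole, DMF, rt
Reagents that add atoms: tert-butyldimethylsilyl chloride, CC(C)(C)[Si](C)(C)Cl
Why: Standard imidazole-mediated silylation protects the primary alcohol against the organolithium and enolate steps that follow.

Step 10
Reactants: 15 tert-butyldimethylsilyl ether of 14
Product: 17 [(2S,3R)-2-(4-benzyloxy-3-methoxyphenyl)-3-(tert-butyldimethylsilyloxymethyl)-7-methoxy-2,3-dihydrobenzofuran-5-yl]methanol, via aldehyde 16 (not isolated)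
Conditions: n-BuLi (1.1 equiv), THF, −78 °C; DMF, −78 → 0 °C; then MeOH, NaBH4, 0 °C
Reagents that add atoms: N,N-dimethylformamide, CN(C)C=O
Why: Bromine–lithium exchange outruns any deprotonation at −78 °C, DMF formylates the aryllithium (Bouveault formylation), and borohydride reduces the liberated aldehyde in the same flask.

Step 11
Reactants: 17 [(2S,3R)-2-(4-benzyloxy-3-methoxyphenyl)-3-(tert-butyldimethylsilyloxymethyl)-7-methoxy-2,3-dihydrobenzofuran-5-yl]methanol
Product: 18 (2S,3R)-2-(4-benzyloxy-3-methoxyphenyl)-5-(bromomethyl)-3-(tert-butyldimethylsilyloxymethyl)-7-methoxy-2,3-dihydrobenzofuran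
Conditions: CBr4, PPh3, CH2Cl2, 0 °C; used crude
Reagents that add atoms: carbon tetrabromide, BrC(Br)(Br)Br
Why: The Appel reaction converts the electron-rich benzylic alcohol into the bromide under neutral conditions that leave silyl and benzyl ethers alone.

**Arm-bearing lactone fragment (steps 12–23)**

Step 12
Reactants: 6 4-bromo-2-methoxyphenol; 19 allyl bromide
Product: 20 1-(allyloxy)-4-bromo-2-methoxybenzene
Conditions: 19 (1.2 equiv), K2CO3, acetone, 56 °C
Reagents that add atoms: none
Why: Williamson etherification of the phenol.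

Step 13
Reactants: 20 1-(allyloxy)-4-bromo-2-methoxybenzene
Product: 21 2-allyl-4-bromo-6-methoxyphenol
Conditions: N,N-diethylaniline, 200 °C
Reagents that add atoms: none
Why: The aromatic Claisen rearrangement delivers the allyl group to the only free ortho position, the para position being blocked by bromine.

Step 14
Reactants: 21 2-allyl-4-bromo-6-methoxyphenol
Product: 22 1-allyl-2-(benzyloxy)-5-bromo-3-methoxybenzene
Conditions: BnBr, K2CO3, DMF, rt
Reagents that add atoms: benzyl bromide, BrCc1ccccc1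
Why: Williamson etherification protects the phenol as the benzyl ether that is removed only in the last step.

Step 15
Reactants: 22 1-allyl-2-(benzyloxy)-5-bromo-3-methoxybenzene
Product: 24 2-[2-(benzyloxy)-5-bromo-3-methoxyphenyl]acetic acid, via arylacetaldehyde 23 (not isolated)
Conditions: OsO4 (1 mol%), Oxone (4 equiv), DMF, rt
Reagents that add atoms: potassium peroxymonosulfate (Oxone), [K+].[O-]S(=O)(=O)OO
Why: Osmium-catalysed oxidative cleavage with Oxone takes the terminal alkene through the aldehyde to the arylacetic acid, the alkene being osmylated far faster than the arene is attacked.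

Step 16
Reactants: 24 2-[2-(benzyloxy)-5-bromo-3-methoxyphenyl]acetic acid; 25 (R)-4-benzyl-2-oxazolidinone
Product: 27 (4R)-4-benzyl-3-{2-[2-(benzyloxy)-5-bromo-3-methoxyphenyl]acetyl}oxazolidin-2-one, via mixed anhydride 26 (not isolated)
Conditions: PivCl, Et3N, THF, −20 °C; then LiCl, 25, −20 °C → rt
Reagents that add atoms: none
Why: Activation as the mixed pivalic anhydride and LiCl-assisted N-acylation attach the auxiliary without strong base, so the acidic arylacetyl CH2 is not enolised.

Step 17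
Reactants: 27 (4R)-4-benzyl-3-{2-[2-(benzyloxy)-5-bromo-3-methoxyphenyl]acetyl}oxazolidin-2-one; 28 4-(benzyloxy)-3-methoxybenzaldehyde
Product: 29 (4R)-4-benzyl-3-[(2R,3R)-2-(2-benzyloxy-5-bromo-3-methoxyphenyl)-3-(4-benzyloxy-3-methoxyphenyl)-3-hydroxypropanoyl]oxazolidin-2-one
Conditions: Bu2BOTf, i-Pr2NEt, CH2Cl2, −78 → 0 °C; 28, −78 → 0 °C; then pH 7 buffer, MeOH, H2O2, 0 °C
Reagents that add atoms: none
Why: In this Evans syn aldol the Z dibutylboron enolate reacts through a Zimmerman–Traxler chair on the face away from the auxiliary benzyl group, which sets C2 and C3 as R,R (mirror image of the outcome established for the S auxiliary), and only the C2 centre is carried into the target.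

Step 18
Reactants: 29 the syn aldol adduct
Product: 30 (1R,2S)-2-(2-benzyloxy-5-bromo-3-methoxyphenyl)-1-(4-benzyloxy-3-methoxyphenyl)propane-1,3-diol
Conditions: LiBH4, H2O (1 equiv), Et2O/THF, 0 °C
Reagents that add atoms: none
Why: Reductive removal of the auxiliary with lithium borohydride gives the 1,3-diol, after which the benzylic C2 is no longer alpha to a carbonyl and cannot epimerise.

Step 19
Reactants: 30 the (1R,2S)-diol
Product: 31 bis(tert-butyldimethylsilyl) ether of 30
Conditions: TBSOTf (2.5 equiv), 2,6-lutidine, CH2Cl2, 0 °C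
Reagents that add atoms: tert-butyldimethylsilyl triflate, CC(C)(C)[Si](C)(C)OS(=O)(=O)C(F)(F)F
Why: The silyl triflate silylates both the primary and the hindered benzylic secondary alcohol, masking the arm as a non-enolisable diol for the basic steps ahead.

Step 20
Reactants: 31 bis(tert-butyldimethylsilyl) ether of 30
Product: 32 4-benzyloxy-3-[(1R,2S)-1-(4-benzyloxy-3-methoxyphenyl)-1,3-bis(tert-butyldimethylsilyloxy)propan-2-yl]-5-methoxybenzaldehyde
Conditions: n-BuLi (1.1 equiv), THF, −78 °C; DMF, −78 → 0 °C; then H2O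
Reagents that add atoms: N,N-dimethylformamide, CN(C)C=O
Why: Bromine–lithium exchange followed by formylation with DMF (Bouveault formylation) turns the aryl bromide into the aldehyde needed for the lactone.

Step 21
Reactants: 32 the arm aldehyde; 33 dimethyl succinate
Product: 34 (E)-4-aryl-3-(methoxycarbonyl)but-3-enoic acid (aryl = the ring of 32)
Conditions: 33 (1.5 equiv), KOt-Bu, t-BuOH, 60 °C; then 1 M HCl to pH 3
Reagents that add atoms: none
Why: The Stobbe condensation (aldol addition, lactonisation to the paraconate, base-induced ring opening) gives the E half-ester and thereby differentiates the two carboxyl groups.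

Step 22
Reactants: 34 the Stobbe half-ester
Product: 35 (3R)-3-(arylmethyl)-4-methoxy-4-oxobutanoic acid (aryl as in 32)
Conditions: H2 (5 bar), [Rh(cod)((S,S)-Et-DuPhos)]BF4 (1 mol%), Et3N (1 equiv), MeOH, rt
Reagents that add atoms: none
Why: Rhodium–DuPhos asymmetric hydrogenation of the itaconate-type half-ester, with the carboxylate chelating rhodium, sets the new centre as R under ligand control, and homogeneous rhodium does not cleave benzyl ethers.

Step 23
Reactants: 35 the (R)-succinate half-ester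
Product: 37 (4R)-4-(arylmethyl)dihydrofuran-2(3H)-one (aryl as in 32), via hydroxy acid 36 (not isolated)
Conditions: KOH (1 equiv), EtOH; CaCl2, NaBH4, EtOH, −10 °C → rt; then 1 M HCl to pH 3, rt
Reagents that add atoms: none
Why: Calcium borohydride reduces the methyl ester but not the carboxylate salt, and acidification closes the γ-lactone, so the ester carbon becomes the ring CH2O and the R centre is untouched.

**Fragment coupling and endgame (steps 24–27)**

Step 24
Reactants: 37 the (R)-β-benzyl lactone; 18 the benzylic bromide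
Product: 38 (3R,4R)-3-(dihydrobenzofuran-5-ylmethyl)-4-(arylmethyl)dihydrofuran-2(3H)-one carrying three benzyl and three tert-butyldimethylsilyl ethers
Conditions: LiHMDS (1.05 equiv), THF, −78 °C; then 18 (1.1 equiv), DMPU, −78 → −30 °C
Reagents that add atoms: none
Why: Alkylation of the lactone lithium enolate by the benzylic bromide occurs anti to the β-benzyl group, which gives the trans 3R,4R lactone (the standard entry to dibenzylbutyrolactones).

Step 25
Reactants: 38 the fully protected lactone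
Product: 39 the triol (secondary benzylic alcohol and two primary alcohols free, three benzyl ethers kept)
Conditions: TBAF, AcOH, THF, rt → 40 °C
Reagents that add atoms: none
Why: Fluoride cleaves all three silyl ethers, and the acetic acid buffer keeps the lactone and its α-centre undisturbed.

Step 26
Reactants: 39 the triol
Product: 40 the tri-O-benzyl ketone with the (S)-configured α-aryl β-hydroxy ketone arm
Conditions: activated MnO2 (20 equiv), CH2Cl2, rt
Reagents that add atoms: none
Why: MnO2 oxidises only the benzylic secondary alcohol activated by the para-alkoxyaryl ring and leaves both primary aliphatic alcohols, under neutral conditions that should not epimerise the newly enolisable centre.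

Step 27
Reactants: 40 the tri-O-benzyl ketone
Product: 41 CNP0111438.1
Conditions: H2 (1 atm), 10% Pd/C, EtOAc/EtOH, rt, no acid
Reagents that add atoms: none
Why: Neutral hydrogenolysis at 1 atm removes the three aryl benzyl ethers and should spare the electron-rich aryl ketone, the lactone and the benzylic C–O bond of the dihydrobenzofuran, while avoiding the acid that would cyclodehydrate the ortho-hydroxyaryl ketone.

**Compound list**

1 | 2'-hydroxy-3'-methoxyacetophenone | COc1cccc(C(C)=O)c1O | starting material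
2 | 5'-bromo-2'-hydroxy-3'-methoxyacetophenone | COc1cc(Br)cc(C(C)=O)c1O | intermediate
3 | N,N-dimethylformamide dimethyl acetal | COC(OC)N(C)C | starting material
4 | (E)-1-(5-bromo-2-hydroxy-3-methoxyphenyl)-3-(dimethylamino)prop-2-en-1-one | COc1cc(Br)cc(C(=O)/C=C/N(C)C)c1O | intermediate
5 | 6-bromo-8-methoxy-4H-chromen-4-one | COc1cc(Br)cc2c(=O)ccoc12 | intermediate
6 | 4-bromo-2-methoxyphenol | COc1cc(Br)ccc1O | starting material
7 | 4-bromo-2-methoxyphenyl pivalate | COc1cc(Br)ccc1OC(=O)C(C)(C)C | intermediate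
8 | [3-methoxy-4-(pivaloyloxy)phenyl]boronic acid | COc1cc(B(O)O)ccc1OC(=O)C(C)(C)C | intermediate
9 | (2S)-6-bromo-8-methoxy-2-[3-methoxy-4-(pivaloyloxy)phenyl]chroman-4-one | O=C1C[C@@H](c2ccc(OC(=O)C(C)(C)C)c(OC)c2)Oc2c(OC)cc(Br)cc21 | intermediate
10 | (2S)-6-bromo-4,8-dimethoxy-2-[3-methoxy-4-(pivaloyloxy)phenyl]-2H-chromene | COC1=C[C@@H](c2ccc(OC(=O)C(C)(C)C)c(OC)c2)Oc2c(OC)cc(Br)cc21 | intermediate
11 | (2R,3R)-3-[acetoxy(phenyl)-λ3-iodanyl]-6-bromo-4,4,8-trimethoxy-2-[3-methoxy-4-(pivaloyloxy)phenyl]chromane, iodine trans to the 2-aryl group | COC1(OC)[C@H](I(OC(C)=O)c2ccccc2)[C@@H](c2ccc(OC(=O)C(C)(C)C)c(OC)c2)Oc2c(OC)cc(Br)cc21 | intermediate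
12 | methyl (2S,3S)-5-bromo-7-methoxy-2-[3-methoxy-4-(pivaloyloxy)phenyl]-2,3-dihydrobenzofuran-3-carboxylate (trans) | COC(=O)[C@H]1c2cc(Br)cc(OC)c2O[C@@H]1c1ccc(OC(=O)C(C)(C)C)c(OC)c1 | intermediate
13 | 4-[(2S,3R)-5-bromo-3-(hydroxymethyl)-7-methoxy-2,3-dihydrobenzofuran-2-yl]-2-methoxyphenol | OC[C@H]1c2cc(Br)cc(OC)c2O[C@@H]1c1ccc(O)c(OC)c1 | intermediate
14 | [(2S,3R)-2-(4-benzyloxy-3-methoxyphenyl)-5-bromo-7-methoxy-2,3-dihydrobenzofuran-3-yl]methanol | OC[C@H]1c2cc(Br)cc(OC)c2O[C@@H]1c1ccc(OCc2ccccc2)c(OC)c1 | intermediate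
15 | (2S,3R)-2-(4-benzyloxy-3-methoxyphenyl)-5-bromo-3-(tert-butyldimethylsilyloxymethyl)-7-methoxy-2,3-dihydrobenzofuran | CC(C)(C)[Si](C)(C)OC[C@H]1c2cc(Br)cc(OC)c2O[C@@H]1c1ccc(OCc2ccccc2)c(OC)c1 | intermediate
16 | (2S,3R)-2-(4-benzyloxy-3-methoxyphenyl)-3-(tert-butyldimethylsilyloxymethyl)-7-methoxy-2,3-dihydrobenzofuran-5-carbaldehyde | CC(C)(C)[Si](C)(C)OC[C@H]1c2cc(C=O)cc(OC)c2O[C@@H]1c1ccc(OCc2ccccc2)c(OC)c1 | intermediate
17 | [(2S,3R)-2-(4-benzyloxy-3-methoxyphenyl)-3-(tert-butyldimethylsilyloxymethyl)-7-methoxy-2,3-dihydrobenzofuran-5-yl]methanol | CC(C)(C)[Si](C)(C)OC[C@H]1c2cc(CO)cc(OC)c2O[C@@H]1c1ccc(OCc2ccccc2)c(OC)c1 | intermediate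
18 | (2S,3R)-2-(4-benzyloxy-3-methoxyphenyl)-5-(bromomethyl)-3-(tert-butyldimethylsilyloxymethyl)-7-methoxy-2,3-dihydrobenzofuran | CC(C)(C)[Si](C)(C)OC[C@H]1c2cc(CBr)cc(OC)c2O[C@@H]1c1ccc(OCc2ccccc2)c(OC)c1 | intermediate
19 | allyl bromide | C=CCBr | starting material
20 | 1-(allyloxy)-4-bromo-2-methoxybenzene | C=CCOc1ccc(Br)cc1OC | intermediate
21 | 2-allyl-4-bromo-6-methoxyphenol | C=CCc1cc(Br)cc(OC)c1O | intermediate
22 | 1-allyl-2-(benzyloxy)-5-bromo-3-methoxybenzene | C=CCc1cc(Br)cc(OC)c1OCc1ccccc1 | intermediate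
23 | 2-[2-(benzyloxy)-5-bromo-3-methoxyphenyl]acetaldehyde | O=CCc1cc(Br)cc(OC)c1OCc1ccccc1 | intermediate
24 | 2-[2-(benzyloxy)-5-bromo-3-methoxyphenyl]acetic acid | OC(=O)Cc1cc(Br)cc(OC)c1OCc1ccccc1 | intermediate
25 | (R)-4-benzyl-2-oxazolidinone | O=C1N[C@H](Cc2ccccc2)CO1 | starting material
26 | mixed anhydride of 24 with pivalic acid | CC(C)(C)C(=O)OC(=O)Cc1cc(Br)cc(OC)c1OCc1ccccc1 | intermediate
27 | (4R)-4-benzyl-3-{2-[2-(benzyloxy)-5-bromo-3-methoxyphenyl]acetyl}oxazolidin-2-one | O=C(Cc1cc(Br)cc(OC)c1OCc1ccccc1)N1[C@H](Cc2ccccc2)COC1=O | intermediate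
28 | 4-(benzyloxy)-3-methoxybenzaldehyde | COc1cc(C=O)ccc1OCc1ccccc1 | starting material
29 | (4R)-4-benzyl-3-[(2R,3R)-2-(2-benzyloxy-5-bromo-3-methoxyphenyl)-3-(4-benzyloxy-3-methoxyphenyl)-3-hydroxypropanoyl]oxazolidin-2-one | COc1cc([C@H](O)[C@H](C(=O)N2[C@H](Cc3ccccc3)COC2=O)c2cc(Br)cc(OC)c2OCc2ccccc2)ccc1OCc1ccccc1 | intermediate
30 | (1R,2S)-2-(2-benzyloxy-5-bromo-3-methoxyphenyl)-1-(4-benzyloxy-3-methoxyphenyl)propane-1,3-diol | COc1cc([C@H](O)[C@H](CO)c2cc(Br)cc(OC)c2OCc2ccccc2)ccc1OCc1ccccc1 | intermediate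
31 | (1R,2S)-2-(2-benzyloxy-5-bromo-3-methoxyphenyl)-1-(4-benzyloxy-3-methoxyphenyl)-1,3-bis(tert-butyldimethylsilyloxy)propane | COc1cc([C@H](O[Si](C)(C)C(C)(C)C)[C@H](CO[Si](C)(C)C(C)(C)C)c2cc(Br)cc(OC)c2OCc2ccccc2)ccc1OCc1ccccc1 | intermediate
32 | 4-benzyloxy-3-[(1R,2S)-1-(4-benzyloxy-3-methoxyphenyl)-1,3-bis(tert-butyldimethylsilyloxy)propan-2-yl]-5-methoxybenzaldehyde | COc1cc([C@H](O[Si](C)(C)C(C)(C)C)[C@H](CO[Si](C)(C)C(C)(C)C)c2cc(C=O)cc(OC)c2OCc2ccccc2)ccc1OCc1ccccc1 | intermediate
33 | dimethyl succinate | COC(=O)CCC(=O)OC | starting material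
34 | (E)-4-{4-benzyloxy-3-[(1R,2S)-1-(4-benzyloxy-3-methoxyphenyl)-1,3-bis(tert-butyldimethylsilyloxy)propan-2-yl]-5-methoxyphenyl}-3-(methoxycarbonyl)but-3-enoic acid | COc1cc([C@H](O[Si](C)(C)C(C)(C)C)[C@H](CO[Si](C)(C)C(C)(C)C)c2cc(/C=C(/C(=O)OC)CC(=O)O)cc(OC)c2OCc2ccccc2)ccc1OCc1ccccc1 | intermediate
35 | (3R)-3-{4-benzyloxy-3-[(1R,2S)-1-(4-benzyloxy-3-methoxyphenyl)-1,3-bis(tert-butyldimethylsilyloxy)propan-2-yl]-5-methoxybenzyl}-4-methoxy-4-oxobutanoic acid | COc1cc([C@H](O[Si](C)(C)C(C)(C)C)[C@H](CO[Si](C)(C)C(C)(C)C)c2cc(C[C@H](CC(=O)O)C(=O)OC)cc(OC)c2OCc2ccccc2)ccc1OCc1ccccc1 | intermediate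
36 | (3R)-3-{4-benzyloxy-3-[(1R,2S)-1-(4-benzyloxy-3-methoxyphenyl)-1,3-bis(tert-butyldimethylsilyloxy)propan-2-yl]-5-methoxybenzyl}-4-hydroxybutanoic acid | COc1cc([C@H](O[Si](C)(C)C(C)(C)C)[C@H](CO[Si](C)(C)C(C)(C)C)c2cc(C[C@H](CC(=O)O)CO)cc(OC)c2OCc2ccccc2)ccc1OCc1ccccc1 | intermediate
37 | (4R)-4-{4-benzyloxy-3-[(1R,2S)-1-(4-benzyloxy-3-methoxyphenyl)-1,3-bis(tert-butyldimethylsilyloxy)propan-2-yl]-5-methoxybenzyl}dihydrofuran-2(3H)-one | COc1cc([C@H](O[Si](C)(C)C(C)(C)C)[C@H](CO[Si](C)(C)C(C)(C)C)c2cc(C[C@H]3COC(=O)C3)cc(OC)c2OCc2ccccc2)ccc1OCc1ccccc1 | intermediate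
38 | (3R,4R)-3-{[(2S,3R)-2-(4-benzyloxy-3-methoxyphenyl)-3-(tert-butyldimethylsilyloxymethyl)-7-methoxy-2,3-dihydrobenzofuran-5-yl]methyl}-4-{4-benzyloxy-3-[(1R,2S)-1-(4-benzyloxy-3-methoxyphenyl)-1,3-bis(tert-butyldimethylsilyloxy)propan-2-yl]-5-methoxybenzyl}dihydrofuran-2(3H)-one | COc1cc([C@H](O[Si](C)(C)C(C)(C)C)[C@H](CO[Si](C)(C)C(C)(C)C)c2cc(C[C@H]3COC(=O)[C@@H]3Cc3cc(OC)c4c(c3)[C@H](CO[Si](C)(C)C(C)(C)C)[C@@H](c3ccc(OCc5ccccc5)c(OC)c3)O4)cc(OC)c2OCc2ccccc2)ccc1OCc1ccccc1 | intermediate
39 | triol: 38 with all three silyl ethers cleaved, arm (1R,2S)-1,3-diol, benzyl ethers kept | COc1cc([C@H](O)[C@H](CO)c2cc(C[C@H]3COC(=O)[C@@H]3Cc3cc(OC)c4c(c3)[C@H](CO)[C@@H](c3ccc(OCc5ccccc5)c(OC)c3)O4)cc(OC)c2OCc2ccccc2)ccc1OCc1ccccc1 | intermediate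
40 | tri-O-benzyl ether of the target, arm (2S)-3-hydroxy-1-(4-benzyloxy-3-methoxyphenyl)-1-oxopropan-2-yl | COc1cc(C(=O)[C@H](CO)c2cc(C[C@H]3COC(=O)[C@@H]3Cc3cc(OC)c4c(c3)[C@H](CO)[C@@H](c3ccc(OCc5ccccc5)c(OC)c3)O4)cc(OC)c2OCc2ccccc2)ccc1OCc1ccccc1 | intermediate
41 | CNP0111438.1, (3R,4R)-3-{[(2S,3R)-3-(hydroxymethyl)-2-(4-hydroxy-3-methoxyphenyl)-7-methoxy-2,3-dihydrobenzofuran-5-yl]methyl}-4-{4-hydroxy-3-[(2S)-3-hydroxy-1-(4-hydroxy-3-methoxyphenyl)-1-oxopropan-2-yl]-5-methoxybenzyl}dihydrofuran-2(3H)-one | COc1cc(C(=O)[C@H](CO)c2cc(C[C@H]3COC(=O)[C@@H]3Cc3cc(OC)c4c(c3)[C@H](CO)[C@@H](c3ccc(O)c(OC)c3)O4)cc(OC)c2O)ccc1O | target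

**Step count and risk**

Total step count: 27. Longest linear sequence: 16 steps (steps 12–27, from 6 and 19); the dihydrobenzofuran branch (steps 1, 2, 5–11, with 3 and 4 as a two-step side branch) joins at step 24.

Steps most likely to fail:

1. Step 6. The 2-aryl group may migrate instead of ring A, the heterocycle may simply be dehydrogenated, or acid-induced ring opening at C2 may erode the enantiomeric purity. Fallback, setting out from 9 and returning at 12: the same C3–C3a bond is made by a Wolff ring contraction. Kinetic enolisation of 9 (LiHMDS, THF, −78 °C) and trifluoroacetylation with CF3CO2CH2CF3 should give the 3-trifluoroacetyl flavanone F1. Detrifluoroacetylative diazo transfer (MsN3, Et3N, MeCN) should give the 3-diazoflavanone F2. Irradiation in MeOH makes the ring A carbon migrate to the carbene carbon and traps the ketene as the methyl ester, expected as a mixture of 12 and its cis epimer F3. DBU in CH2Cl2 then equilibrates F3 to the trans ester 12 without touching the pivalate.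

2. Step 5. Facial selectivity may be poor on this substituted chromone, the aryl ester boronic acid may protodeboronate, or reversible ring opening of the product may cause partial racemisation. Fallback, setting out from 5 and 8 and returning at 9: addition with the achiral catalyst [Rh(OH)(cod)]2 (dioxane/H2O) should give the racemic flavanone F4. Kinetic resolution by asymmetric transfer hydrogenation (the antipode of RuCl(p-cymene)(TsDPEN) that reduces the 2R ketone, HCO2H/Et3N) would then convert the unwanted enantiomer into the cis flavan-4-ol F5 and leave 9, which is separated by chromatography.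

3. Step 26. Oxidation of the hindered benzylic alcohol may be sluggish, and the newly enolisable α-aryl β-hydroxy ketone centre may epimerise or lose water on the oxide surface. Fallback, setting out from 39 and returning at 40: selective silylation of the two primary alcohols (TBSCl, imidazole, CH2Cl2, −20 °C) should give the bis-silyl ether F6 with only the benzylic alcohol free. Pyridine-buffered Dess–Martin periodinane then gives ketone F7. HF·pyridine in THF/pyridine removes the silyl groups under weakly acidic conditions to give 40.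

Further compounds

F1 | step 6 | (2S)-6-bromo-8-methoxy-2-[3-methoxy-4-(pivaloyloxy)phenyl]-3-(trifluoroacetyl)chroman-4-one, C2 as in 9 | O=C1C(C(=O)C(F)(F)F)[C@@H](c2ccc(OC(=O)C(C)(C)C)c(OC)c2)Oc2c(OC)cc(Br)cc21
F2 | step 6 | 3-diazo derivative of 9, C2 as in 9 | O=C1C(=[N+]=[N-])[C@@H](c2ccc(OC(=O)C(C)(C)C)c(OC)c2)Oc2c(OC)cc(Br)cc21
F3 | step 6 | methyl (2S,3R)-5-bromo-7-methoxy-2-[3-methoxy-4-(pivaloyloxy)phenyl]-2,3-dihydrobenzofuran-3-carboxylate (cis epimer of 12) | COC(=O)[C@@H]1c2cc(Br)cc(OC)c2O[C@@H]1c1ccc(OC(=O)C(C)(C)C)c(OC)c1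
F4 | step 5 | racemic 6-bromo-8-methoxy-2-[3-methoxy-4-(pivaloyloxy)phenyl]chroman-4-one | O=C1CC(c2ccc(OC(=O)C(C)(C)C)c(OC)c2)Oc2c(OC)cc(Br)cc21
F5 | step 5 | (2R,4R)-6-bromo-8-methoxy-2-[3-methoxy-4-(pivaloyloxy)phenyl]chroman-4-ol (cis) | O[C@@H]1C[C@H](c2ccc(OC(=O)C(C)(C)C)c(OC)c2)Oc2c(OC)cc(Br)cc21
F6 | step 26 | 39 with both primary alcohols as tert-butyldimethylsilyl ethers, benzylic alcohol free | COc1cc([C@H](O)[C@H](CO[Si](C)(C)C(C)(C)C)c2cc(C[C@H]3COC(=O)[C@@H]3Cc3cc(OC)c4c(c3)[C@H](CO[Si](C)(C)C(C)(C)C)[C@@H](c3ccc(OCc5ccccc5)c(OC)c3)O4)cc(OC)c2OCc2ccccc2)ccc1OCc1ccccc1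
F7 | step 26 | 40 with both primary alcohols as tert-butyldimethylsilyl ethers | COc1cc(C(=O)[C@H](CO[Si](C)(C)C(C)(C)C)c2cc(C[C@H]3COC(=O)[C@@H]3Cc3cc(OC)c4c(c3)[C@H](CO[Si](C)(C)C(C)(C)C)[C@@H](c3ccc(OCc5ccccc5)c(OC)c3)O4)cc(OC)c2OCc2ccccc2)ccc1OCc1ccccc1
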